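**Two plateaus.** Target reads 35.2% of the substrate charged in the north-east run and 50.8% in the north-west run, each the mean of the last three readings, and these two runs have to carry us to two new flasks.

| setting | north-east | north-west | spring | noon |
|---|---|---|---|---|
| substrate | 0.52 M | 1 M | 1.5 M | 0.69 M |
| partner | 1.38 M | 1.38 M | 1.38 M | 1.38 M |
| temperature | 35 °C | 50 °C |  |  |
| remark | run made earlier | run made earlier | at 40 °C throughout | at 60 °C until 1.5 min, from then on at 40 °C |
| time |  |  | 4.0 min | 8.0 min |

| north-east: time / min | north-east: target / % | north-west: time / min | north-west: target / % |
|---|---|---|---|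
| 1.50 | 22.7 | 0.833 | 41.2 |
| 5.00 | 35.1 | 2.00 | 51.0 |
| 8.00 | 35.5 | 4.00 | 50.2 |
| 15.0 | 35.1 | 6.00 | 51.3 |

(standard deviation of a reading: 1 percentage point)

1. which of the two ends with the higher amount of target, in percent of the substrate charged ("neither" if they lie within 2 percentage points) (spring / noon / neither)
2. target at the end, in percent of the substrate charged, spring
3. target at the end, in percent of the substrate charged, noon

**Side odds.** We read each plateau as a split under kinetic control: the substrate is used up, part going to target and part lost in a step that takes one partner each. Partner then averages 87.8% of its charge in the north-east run and 82.2% in the north-west run. The north-east run has side odds of 2.09, meaning lost substrate over target, divided by that mean fraction of partner, and the north-west run has 1.18. Taking the logarithm as straight in temperature gives 1.73 at 40 °C and 0.802 at 60 °C. The rates of approach to the plateau, read from the first reading of each run, 0.689 min⁻¹ and 2.00 min⁻¹, give 0.982 min⁻¹ and 4.06 min⁻¹ the same way.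

**Noon's bracket.** By this estimate noon keeps 0.227% of its substrate at 1.5 min, so we reckon its split at 60 °C. Holding noon's partner at its full charge throughout gives our floor for target, 55.5%. In this reckoning noon's partner stays above what that loss leaves, which puts our ceiling for target at 61.6%. The share that agrees with its own mean partner is 58.2%, and that is our figure for noon.

**Spring's bracket.** The same steps for spring at 40 °C give 36.7% and 65.0%, tightened to 45.2%. With 1.97% of substrate estimated left at 4.0 min, we commit to 44.3%.

**The check.** The forecast gives 34.8% for spring and 40.8% for noon, saying of noon's cool stretch “which erases its 60 °C history”, and both lie below our brackets. Spring ends at 44.2% and noon at 57.2%, so noon holds more target.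

    substrate → target (k = 0.0460 s⁻¹, Ea = 83.0 kJ mol⁻¹)
    substrate + partner → side product A (k = 0.0130 M⁻¹ s⁻¹, Ea = 57.0 kJ mol⁻¹)
    substrate + partner → side product B (k = 0.0150 M⁻¹ s⁻¹, Ea = 48.0 kJ mol⁻¹)
    (constants at 60 °C)

**Hot start.** Noon already holds 57.2% of target at 1.50 min, with 0.0936% of substrate left. Now take spring's recipe at 55 °C, held for spring's 4.0 min. The side odds become 0.971, and the share that agrees with its own mean partner is 57.3%. That flask ends with 0% of substrate and 57.4% of target.

All runs stem from a simulated flask with made-up constants, and the scatter is random.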